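**Analysis of the target**

Bromoiesol A (13) is a triaryl diether without any stereocenter, and its diaryl ether axes are not expected to be configurationally stable, so nothing stereochemical has to be set. Ring A is a phenol with the hydroxyl on C1, an ether oxygen on C2, bromine on C3 and C5 and hydrogen on C4 and C6. The central ring B carries the two ether oxygens on neighbouring carbons C1 (to ring A) and C2 (to ring C), bromine on C3, C4 and C5 and one hydrogen on C6; ring C is a 2,4-dibromophenyl group. The sensitive groups are the seven aryl C–Br bonds, which exclude organolithium reagents, hot low-valent transition metals and ordinary catalytic hydrogenation, and the free phenol, which is open to oxidation and to further electrophilic substitution. The first difficulty is that both ether bonds are hindered: the ring A oxygen on C2 lies between C1–OH and C3–Br, and the two oxygens of ring B flank each other and C3–Br. The second is that neither bromine pattern is the one a phenol hydroxyl would direct, since ring A has its bromines meta to the hydroxyl and ring B has three in a row. The strategy rests on C4–H of ring A, which is para to C1–OH and sits between the bromines on C3 and C5: with an acylamino group on C4, ring A is a 4-acylaminophenol brominated on both sides of nitrogen, and its two-electron oxidation gives a symmetric quinone imine that is electrophilic at C2. Ring B shows the same pattern when its C4–Br is read as a former nitrogen.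

**Retrosynthetic reasoning**

The last bond made is C4–H of ring A. Target 13 is traced back through diazonium salt 12 to aminophenol 11, and 11 to its N-acetyl derivative 10. This puts a nitrogen para to the hydroxyl and between the two bromines, which is the substitution pattern needed for the ether-forming step. The forward steps, amide hydrolysis and reductive loss of the diazonium group, must leave seven C–Br bonds and two diaryl ethers untouched.

Amide 10 is cut at the O–C2 bond of ring A, giving the ring B–C phenol 9 and quinone imine 4. A cut on the ring B side would need a substitution at an unactivated, fully flanked carbon of a polybromoarene. On the ring A side, 4 is a ring A with reversed polarity, and its carbon ortho to the ring oxygen is an acceptor. Because 4 is symmetrical, the two acceptor carbons are the same, and the bromines and the nitrogen of ring A are already in place. The forward reaction has to make the phenoxide of 9 add through oxygen at that C–H carbon and nowhere else.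

Quinone imine 4 is traced back to acetamidophenol 3 by removal of two electrons and two protons at an anode. The oxidation is a step of its own, run with no phenoxide in the cell, so that only 3 meets the electrode and 4 reaches the nucleophile free of electrolyte.

Phenol 9 is traced back through diazonium salt 8 to aminophenol 7, so that the middle bromine of ring B (C4–Br) comes from a C–N bond by a Sandmeyer exchange. This gives ring B the same nitrogen-centred pattern as ring A.

Aminophenol 7 comes from amide 6, and 6 is cut at the O–C2 bond of ring B into the same electrophile 4 and phenol 5. One reaction type therefore makes both ether bonds, and ring C arrives with its two bromines in place.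

Acetamidophenol 3 comes from methyl ether 2 by O-demethylation, and 2 from aniline 1 by N-acetylation. The bromines of 1 lie ortho to nitrogen, so their positions are fixed in a purchased compound.

**Alternatives that were turned down**

Alternative 1: The O–C1 bond of ring C is cut in 1,2,3-tribromo-5-methoxy-4-phenoxybenzene (A1), a ring B–C precursor in which ring C has no bromine yet. The aryne precursor would be 2-(trimethylsilyl)phenyl trifluoromethanesulfonate (A3). In the forward key step a fluoride source would convert A3 into benzyne (A4), the phenoxide of 4,5,6-tribromo-2-methoxyphenol (A2) would add to A4, and the aryl anion would be protonated to give A1.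
- For it: A3 is a bench-stable reagent and A4 is small and very reactive, so the hindered hydroxyl of A2 should be arylated at room temperature without a metal that could insert into C–Br bonds. A2 has the bromine pattern expected from exhaustive bromination of its unbrominated parent.
- Against it: the aryl anion formed after the addition sits next to a tribromoarene and can attack bromine instead of taking a proton, which would scramble the halogens. Ring C then needs a twofold bromination that must leave C6 of ring B alone. The ring A ether, at an even more hindered oxygen, is not addressed and needs a second method.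
- Comparison: to phenol 9 this route is as short or shorter (arylation, dibromination and demethylation from A2, against six steps here). The chosen strategy offers instead one bond-forming reaction for both ethers, and rings that enter with every bromine fixed.

Alternative 2: The three C–Br bonds of ring B are cut in 3,5-dibromo-2-(3,4,5-tribromo-2-hydroxyphenoxy)benzaldehyde (A5). In the forward key step a threefold electrophilic bromination in a carboxylic acid solvent would substitute the phenol ring of 3,5-dibromo-2-(2-hydroxyphenoxy)benzaldehyde (A6) ortho and para to the hydroxyl (C3, C5) and then at C4, para to the aryloxy oxygen.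
- For it: A6 should be available in one SNAr step, the reagents are cheap, and the formyl group of A5 is a masked ring A hydroxyl (Baeyer–Villiger oxidation).
- Against it: the third bromine must enter C4, which is meta to the hydroxyl, lies between two bromines and is activated only by an electron-poor aryloxy group, so C6 competes. The aldehyde is exposed to an oxidant. After A5, ring C must still be attached to the most hindered hydroxyl of the molecule, between C3–Br and the ring A oxygen.
- Comparison: on paper it is shorter and cheaper than the chosen route. Its regiochemistry rests on a small electronic preference and its hardest ether bond comes last, whereas here each bromine position is fixed by 1, by 5 or by a nitrogen on a defined carbon.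

Alternative 3: Four C–Br bonds (C3 and C5 of ring B, C2 and C4 of ring C) are cut in 2,6-dibromo-4-(2,4-dibromo-6-methoxyphenoxy)-3-(2,4-dibromophenoxy)aniline (A7). In the forward key step four equivalents of an N-bromoimide would brominate 4-(2,4-dibromo-6-methoxyphenoxy)-3-phenoxyaniline (A8) twice ortho to the amino group and twice on the unsubstituted phenoxy ring. A8 would come from an SNAr reaction para to a nitro group and reduction of that group; after A7 the amino group would be exchanged for bromine and the methyl ether cleaved.
- For it: one nitrogen activates the ether formation, directs two bromines and becomes the third. The sequence is short, about five steps. Its Sandmeyer step runs on an aniline without a free phenol, which is cleaner than steps 6 and 9 here; on that point it is stronger.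
- Against it: the four brominations differ widely in rate. The last one, ortho on the already para-brominated ring C, has to outrun substitution at C6 of ring B and oxidation of the 2,6-dibromoaniline by excess reagent. Under- and over-brominated diaryl ethers would be hard to separate.
- Comparison: shorter than the chosen route, but dependent on a fourfold electrophilic bromination across two rings. The chosen route performs no electrophilic bromination on any diaryl ether.

Key step: step 7

Assumption: quinone imine 4 is taken to be isolable as a crude solid and to persist for some hours in dry aprotic medium at or below 0 °C, as N-acylquinone imines do; because it is not stored, step 3 is run on two portions of 3, one directly before step 4 and one directly before step 7, and is counted once. Locants for 3 and 4 in the steps follow the name of 3 (nitrogen on C1, oxygen on C4).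

**Route**

Step 1
Reactants: 1 2,6-dibromo-4-methoxyaniline
Product: 2 N-(2,6-dibromo-4-methoxyphenyl)acetamide
Conditions: Ac2O, cat. H2SO4, AcOH, 60 °C
Reagents that add atoms: acetic anhydride, CC(=O)OC(C)=O
Why: N-acylation of a hindered, weakly basic aniline under acid catalysis; the moderate temperature should hold the reaction at the monoacetyl stage, and the methyl ether and aryl bromides are inert.

Step 2
Reactants: 2 N-(2,6-dibromo-4-methoxyphenyl)acetamide
Product: 3 N-(2,6-dibromo-4-hydroxyphenyl)acetamide
Conditions: BBr3 (3 equiv), CH2Cl2, −78 °C → rt; then H2O
Reagents that add atoms: none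
Why: Lewis-acid cleavage of an aryl methyl ether (BBr3 demethylation); the excess allows for coordination to the amide, which survives together with the aryl bromides.

Step 3
Reactants: 3 N-(2,6-dibromo-4-hydroxyphenyl)acetamide
Product: 4 N-(2,6-dibromo-4-oxocyclohexa-2,5-dien-1-ylidene)acetamide (N-acetylquinone imine)
Conditions: 2,6-lutidine (2.2 equiv), Bu4NBF4, dry MeCN, graphite felt anode, Pt cathode, divided cell, 0 °C, 2.0 F/mol; then MeCN removed below 0 °C, residue taken up in cold dry Et2O, salts filtered off under Ar, evaporation below 0 °C; used at once
Reagents that add atoms: none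
Why: Anodic two-electron, two-proton oxidation of a 4-acetamidophenol to its N-acylquinone imine, the electrochemical counterpart of the oxidation of such amidophenols with Ag2O; the hindered base 2,6-lutidine takes up the protons without adding to the product, the divided cell keeps 4 away from the cathode, and the charge of two faradays per mole with no nucleophile present stops the reaction at 4.

Step 4
Reactants: 4 N-(2,6-dibromo-4-oxocyclohexa-2,5-dien-1-ylidene)acetamide; 5 2,4-dibromophenol
Product: 6 N-[2,6-dibromo-3-(2,4-dibromophenoxy)-4-hydroxyphenyl]acetamide
Conditions: 5 (2 equiv), Cs2CO3 (2.5 equiv), MeCN, 0 °C; 4 (1.0 equiv) in MeCN added dropwise, 0 °C → rt; then aq. Na2S2O4, dil. HCl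
Reagents that add atoms: none
Why: The caesium phenoxide of 5 should add through oxygen to C3 of 4, the unsubstituted carbon ortho to the quinone oxygen (1,4-addition to the N-acylimine, an oxa-Michael reaction), after which tautomerization restores the arene. Slow addition of 4 to an excess of the phenoxide keeps the phenoxide of the product from competing for 4.

Step 5
Reactants: 6 N-[2,6-dibromo-3-(2,4-dibromophenoxy)-4-hydroxyphenyl]acetamide
Product: 7 4-amino-3,5-dibromo-2-(2,4-dibromophenoxy)phenol
Conditions: conc. HCl/1,4-dioxane (1:1), reflux, N2; then NaHCO3 to pH 6–7
Reagents that add atoms: none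
Why: Acid-catalysed amide hydrolysis; the 2,6-dibromoanilide is hindered and needs forcing conditions, which the diaryl ether, the aryl bromides and the phenol tolerate, and exclusion of air protects the 4-aminophenol.

Step 6
Reactants: 7 4-amino-3,5-dibromo-2-(2,4-dibromophenoxy)phenol
Product: 9 3,4,5-tribromo-2-(2,4-dibromophenoxy)phenol, via diazonium salt 8 (not isolated)
Conditions: a) NaNO2, conc. H2SO4, AcOH, 0–10 °C; b) CuBr (0.5 equiv), 48% HBr, 0 → 70 °C
Reagents that add atoms: hydrogen bromide (48% aq.), Br; the bromide is passed on through CuBr, [Cu]Br
Why: Diazotization with nitrosylsulfuric acid, needed for the weakly basic 2,6-dibromoaniline, followed by Sandmeyer bromination. The strongly acidic medium keeps the 4-hydroxy diazonium ion protonated, which should suppress quinone diazide formation and azo coupling.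

Step 7
Reactants: 4 N-(2,6-dibromo-4-oxocyclohexa-2,5-dien-1-ylidene)acetamide; 9 3,4,5-tribromo-2-(2,4-dibromophenoxy)phenol
Product: 10 N-{2,6-dibromo-4-hydroxy-3-[3,4,5-tribromo-2-(2,4-dibromophenoxy)phenoxy]phenyl}acetamide
Conditions: 9 (1.3 equiv), Cs2CO3 (1.5 equiv), MeCN/DMF, 0 °C; 4 (1.0 equiv, freshly made by step 3) in MeCN added dropwise, 0 °C → rt; then aq. Na2S2O4, dil. HCl
Reagents that add atoms: none
Why: In quinone imine 4, the anodic oxidation of step 3 has reversed the polarity of ring A, and C3 and C5, the two equivalent C–H carbons ortho to the ring oxygen, are the β-positions of an N-acylimine. The caesium phenoxide of 9 adds through oxygen to one of them (1,4-addition, an oxa-Michael reaction), the charge is taken up by the amide nitrogen, and loss of the C3 proton restores the benzene ring and makes the addition irreversible. The closest known reaction type is the conjugate addition of thiolate, sulfinate or amine nucleophiles to N-acetylquinone imines generated from 4-acetamidophenols at an anode or with a chemical oxidant, which also takes place ortho to the hydroxyl group; an aryl oxide is a less common partner. No ring is closed and no stereocenter is formed. Site selectivity is needed against attack at C1 (shielded by the two flanking bromines and reversible), against attack at the brominated carbons C2 and C6 (β only to the weaker ketone acceptor and substituted), and against C-attack of the phenoxide (its one free ortho carbon lies next to a bromine on an electron-poor ring, and a caesium phenoxide in a dipolar aprotic solvent reacts at oxygen). Because 4 is made beforehand with no phenoxide present, neither 9 nor the ionized form of 3 can be oxidized at the anode or act as a rival nucleophile; this matters because the two bromines twist the acetamido group of 3 out of conjugation and may bring its oxidation potential close to that of a bromophenoxide. Overreaction is limited by keeping 4 the limiting component and by adding it slowly to an excess of the phenoxide, the surplus of 9 being recovered.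

Step 8
Reactants: 10 N-{2,6-dibromo-4-hydroxy-3-[3,4,5-tribromo-2-(2,4-dibromophenoxy)phenoxy]phenyl}acetamide
Product: 11 4-amino-3,5-dibromo-2-[3,4,5-tribromo-2-(2,4-dibromophenoxy)phenoxy]phenol
Conditions: conc. HCl/1,4-dioxane (1:1), reflux, N2; then NaHCO3 to pH 6–7
Reagents that add atoms: none
Why: Acid-catalysed amide hydrolysis as in step 5; both diaryl ethers and all C–Br bonds are stable to hot mineral acid, and the aminophenol is kept under N2 and used at once.

Step 9
Reactants: 11 4-amino-3,5-dibromo-2-[3,4,5-tribromo-2-(2,4-dibromophenoxy)phenoxy]phenol
Product: 13 bromoiesol A (3,5-dibromo-2-[3,4,5-tribromo-2-(2,4-dibromophenoxy)phenoxy]phenol), via diazonium salt 12 (not isolated)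
Conditions: a) NaNO2, conc. H2SO4, AcOH, 0–5 °C; b) 50% aq. H3PO2, 0 °C → rt
Reagents that add atoms: none
Why: Diazotization with nitrosylsulfuric acid and hydrodediazoniation by hypophosphorous acid (radical chain reduction of the diazonium ion); the aryl radical takes hydrogen from the P–H bond faster than it can attack a neighbouring ring, and the aryl bromides are not reduced.

**Compound list**

1 | 2,6-dibromo-4-methoxyaniline | COc1cc(Br)c(N)c(Br)c1 | starting material
2 | N-(2,6-dibromo-4-methoxyphenyl)acetamide | COc1cc(Br)c(NC(C)=O)c(Br)c1 | intermediate
3 | N-(2,6-dibromo-4-hydroxyphenyl)acetamide | CC(=O)Nc1c(Br)cc(O)cc1Br | intermediate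
4 | N-(2,6-dibromo-4-oxocyclohexa-2,5-dien-1-ylidene)acetamide (N-acetylquinone imine) | CC(=O)N=C1C(Br)=CC(=O)C=C1Br | intermediate
5 | 2,4-dibromophenol | Oc1ccc(Br)cc1Br | starting material
6 | N-[2,6-dibromo-3-(2,4-dibromophenoxy)-4-hydroxyphenyl]acetamide | CC(=O)Nc1c(Br)cc(O)c(Oc2ccc(Br)cc2Br)c1Br | intermediate
7 | 4-amino-3,5-dibromo-2-(2,4-dibromophenoxy)phenol | Nc1c(Br)cc(O)c(Oc2ccc(Br)cc2Br)c1Br | intermediate
8 | 2,6-dibromo-3-(2,4-dibromophenoxy)-4-hydroxybenzenediazonium hydrogen sulfate (not isolated) | N#[N+]c1c(Br)cc(O)c(Oc2ccc(Br)cc2Br)c1Br.OS(=O)(=O)[O-] | intermediate
9 | 3,4,5-tribromo-2-(2,4-dibromophenoxy)phenol | Oc1cc(Br)c(Br)c(Br)c1Oc1ccc(Br)cc1Br | intermediate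
10 | N-{2,6-dibromo-4-hydroxy-3-[3,4,5-tribromo-2-(2,4-dibromophenoxy)phenoxy]phenyl}acetamide | CC(=O)Nc1c(Br)cc(O)c(Oc2cc(Br)c(Br)c(Br)c2Oc2ccc(Br)cc2Br)c1Br | intermediate
11 | 4-amino-3,5-dibromo-2-[3,4,5-tribromo-2-(2,4-dibromophenoxy)phenoxy]phenol | Nc1c(Br)cc(O)c(Oc2cc(Br)c(Br)c(Br)c2Oc2ccc(Br)cc2Br)c1Br | intermediate
12 | 2,6-dibromo-4-hydroxy-3-[3,4,5-tribromo-2-(2,4-dibromophenoxy)phenoxy]benzenediazonium hydrogen sulfate (not isolated) | N#[N+]c1c(Br)cc(O)c(Oc2cc(Br)c(Br)c(Br)c2Oc2ccc(Br)cc2Br)c1Br.OS(=O)(=O)[O-] | intermediate
13 | bromoiesol A (3,5-dibromo-2-[3,4,5-tribromo-2-(2,4-dibromophenoxy)phenoxy]phenol) | Oc1cc(Br)cc(Br)c1Oc1cc(Br)c(Br)c(Br)c1Oc1ccc(Br)cc1Br | target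

**Step count and risk**

Total: 9 steps. Longest linear sequence: 9 steps (1 → 2 → 3 → 4 → 6 → 7 → 9 → 10 → 11 → 13; compound 4 enters in steps 4 and 7 and is made freshly for each by step 3, compound 5 enters once).

Step 7 (key step). The most likely failures are:
- electron transfer from the phenoxide of 9 to the oxidizing quinone imine 4 instead of bond formation, which would return 3 and couple 9 oxidatively;
- slow addition at the congested oxygen of 9, so that 4 decays by hydrolysis or self-condensation;
- addition at a brominated carbon with loss of bromide;
- capture of 4 by the phenoxide of the product.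

Making 4 with Ag2O instead of at the anode would answer a failure of step 3 only, not of the addition. The fallback sets out from 9 and makes the same O–C2 bond by nucleophilic aromatic substitution. The potassium phenoxide of 9 (K2CO3, DMF, 80–100 °C) would displace the fluoride of 3,5-dibromo-2-fluorobenzaldehyde (O=Cc1cc(Br)cc(Br)c1F), activated by its ortho formyl group, to give 3,5-dibromo-2-[3,4,5-tribromo-2-(2,4-dibromophenoxy)phenoxy]benzaldehyde F1. Baeyer–Villiger oxidation with mCPBA in CH2Cl2 would give 3,5-dibromo-2-[3,4,5-tribromo-2-(2,4-dibromophenoxy)phenoxy]phenyl formate F2, and methanolysis (K2CO3, MeOH) would give 13, where the route is rejoined with steps 8 and 9 left out. The weak point of this fallback is the migration of an electron-poor aryl group in the oxidation.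

Step 3. The quinone imine may be lost while the electrolyte is removed, by hydrolysis with traces of water or by self-condensation during concentration, and the electrolysis itself may stall through fouling of the anode by oligomers. The fallback sets out from 3 and replaces the electrode by a solid oxidant. Stirring 3 with dry Ag2O in dry CHCl3 at room temperature, filtration through Celite under Ar and evaporation would give 4 with no electrolyte or amine to separate, and the route is rejoined at 4. No compound outside the route is made on this way, which is listed as F0.

Step 4. The same processes as in step 7 can occur, and in addition 5 has an unhindered free ortho carbon, so C-arylation of the phenoxide is more likely than with 9. The fallback sets out from 5. Chan–Lam coupling with (2-methoxy-5-nitrophenyl)boronic acid (COc1ccc(cc1B(O)O)[N+](=O)[O-]; Cu(OAc)2 20 mol%, pyridine, O2, 4 Å molecular sieves, CH2Cl2) would give 2-(2,4-dibromophenoxy)-1-methoxy-4-nitrobenzene F3. Hydrogenation over sulfided Pt/C, which spares aryl bromides, would give 3-(2,4-dibromophenoxy)-4-methoxyaniline F4. Two equivalents of NBS in MeCN at 0 °C would brominate both positions ortho to the amino group to give 2,6-dibromo-3-(2,4-dibromophenoxy)-4-methoxyaniline F5. BBr3 in CH2Cl2 would cleave the methyl ether and give 7, where the route is rejoined.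

Step 6. The 4-hydroxy diazonium ion can lose its phenolic proton during the transfer into the copper solution and become a quinone diazide, which resists bromide transfer; azo coupling and reduction to the arene are further losses. The fallback sets out from 7 and masks the phenol. O-selective sulfonylation (TsCl, Et3N, CH2Cl2, 0 °C; the amino group between two bromines is too hindered and too weakly nucleophilic to compete) would give 4-amino-3,5-dibromo-2-(2,4-dibromophenoxy)phenyl 4-methylbenzenesulfonate F6. Aprotic halodediazoniation (tert-butyl nitrite, CuBr2, MeCN, 0 → 60 °C) would give 3,4,5-tribromo-2-(2,4-dibromophenoxy)phenyl 4-methylbenzenesulfonate F7, and KOH in MeOH/THF at reflux would cleave the sulfonate and return 9.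

Step 9. Diazotization of the very hindered, weakly basic and poorly soluble amine 11 may stay incomplete, and the hydroxy diazonium ion may again collapse to a quinone diazide before it is reduced. The fallback sets out from 11. Sulfonylation of the phenol (TsCl, Et3N, CH2Cl2) would give 4-amino-3,5-dibromo-2-[3,4,5-tribromo-2-(2,4-dibromophenoxy)phenoxy]phenyl 4-methylbenzenesulfonate F8. Reductive deamination with tert-butyl nitrite in THF at 60 °C, in which the aryl radical takes hydrogen from the solvent, would give 3,5-dibromo-2-[3,4,5-tribromo-2-(2,4-dibromophenoxy)phenoxy]phenyl 4-methylbenzenesulfonate F9. KOH in MeOH/THF at reflux would free the phenol and give 13.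

**Further compounds**

F0 | step 3 | none | none
F1 | step 7 | 3,5-dibromo-2-[3,4,5-tribromo-2-(2,4-dibromophenoxy)phenoxy]benzaldehyde | O=Cc1cc(Br)cc(Br)c1Oc1cc(Br)c(Br)c(Br)c1Oc1ccc(Br)cc1Br
F2 | step 7 | 3,5-dibromo-2-[3,4,5-tribromo-2-(2,4-dibromophenoxy)phenoxy]phenyl formate | O=COc1cc(Br)cc(Br)c1Oc1cc(Br)c(Br)c(Br)c1Oc1ccc(Br)cc1Br
F3 | step 4 | 2-(2,4-dibromophenoxy)-1-methoxy-4-nitrobenzene | COc1ccc(cc1Oc1ccc(Br)cc1Br)[N+](=O)[O-]
F4 | step 4 | 3-(2,4-dibromophenoxy)-4-methoxyaniline | COc1ccc(N)cc1Oc1ccc(Br)cc1Br
F5 | step 4 | 2,6-dibromo-3-(2,4-dibromophenoxy)-4-methoxyaniline | COc1cc(Br)c(N)c(Br)c1Oc1ccc(Br)cc1Br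
F6 | step 6 | 4-amino-3,5-dibromo-2-(2,4-dibromophenoxy)phenyl 4-methylbenzenesulfonate | Cc1ccc(cc1)S(=O)(=O)Oc1cc(Br)c(N)c(Br)c1Oc1ccc(Br)cc1Br
F7 | step 6 | 3,4,5-tribromo-2-(2,4-dibromophenoxy)phenyl 4-methylbenzenesulfonate | Cc1ccc(cc1)S(=O)(=O)Oc1cc(Br)c(Br)c(Br)c1Oc1ccc(Br)cc1Br
F8 | step 9 | 4-amino-3,5-dibromo-2-[3,4,5-tribromo-2-(2,4-dibromophenoxy)phenoxy]phenyl 4-methylbenzenesulfonate | Cc1ccc(cc1)S(=O)(=O)Oc1cc(Br)c(N)c(Br)c1Oc1cc(Br)c(Br)c(Br)c1Oc1ccc(Br)cc1Br
F9 | step 9 | 3,5-dibromo-2-[3,4,5-tribromo-2-(2,4-dibromophenoxy)phenoxy]phenyl 4-methylbenzenesulfonate | Cc1ccc(cc1)S(=O)(=O)Oc1cc(Br)cc(Br)c1Oc1cc(Br)c(Br)c(Br)c1Oc1ccc(Br)cc1Br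
A1 | alternative 1 | 1,2,3-tribromo-5-methoxy-4-phenoxybenzene | COc1cc(Br)c(Br)c(Br)c1Oc1ccccc1
A2 | alternative 1 | 4,5,6-tribromo-2-methoxyphenol | COc1cc(Br)c(Br)c(Br)c1O
A3 | alternative 1 | 2-(trimethylsilyl)phenyl trifluoromethanesulfonate | C[Si](C)(C)c1ccccc1OS(=O)(=O)C(F)(F)F
A4 | alternative 1 | benzyne | C1#CC=CC=C1
A5 | alternative 2 | 3,5-dibromo-2-(3,4,5-tribromo-2-hydroxyphenoxy)benzaldehyde | O=Cc1cc(Br)cc(Br)c1Oc1cc(Br)c(Br)c(Br)c1O
A6 | alternative 2 | 3,5-dibromo-2-(2-hydroxyphenoxy)benzaldehyde | O=Cc1cc(Br)cc(Br)c1Oc1ccccc1O
A7 | alternative 3 | 2,6-dibromo-4-(2,4-dibromo-6-methoxyphenoxy)-3-(2,4-dibromophenoxy)aniline | COc1cc(Br)cc(Br)c1Oc1cc(Br)c(N)c(Br)c1Oc1ccc(Br)cc1Br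
A8 | alternative 3 | 4-(2,4-dibromo-6-methoxyphenoxy)-3-phenoxyaniline | COc1cc(Br)cc(Br)c1Oc1ccc(N)cc1Oc1ccccc1
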